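## Retrosynthetic overview

1. The only C–C disconnection is the aryl–C8 bond (thymol numbering: C8 quaternary carbon, C9 oxirane CH2, C10 CH2O‑acyl). Aryl bromide 1 and oxetan‑3‑one 2 are joined through trilithio arene 3 to give the prochiral oxetanol triol 4, which holds all ten skeletal carbons.
2. Two acyl C–O disconnections follow: the phenol ester from tigloyl chloride 5 (giving 6) and the benzylic ester from isobutyric anhydride 7 (giving 8).
3. Key C–O disconnections: the C10–O–acyl bond and the oxirane C9–O bond both trace back to the oxetane of 8. Enantioselective acylative opening with isobutyryl bromide 9 gives bromohydrin ester 10, and 3‑exo‑tet closure gives target 11.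
4. Ring order: the benzene and oxetane rings are bought (in 1 and 2). The oxetane is opened and the oxirane is the only ring formed, in the last step. The single stereocenter is set in the desymmetrisation.

Assumption: 1, 2, 5, 7 and 9 are bought as such (1 is the catalogue compound 4‑bromo‑3‑hydroxybenzyl alcohol), and the target is taken as drawn, which I read as (R) at the oxirane carbon with an (E)‑2‑methylbut‑2‑enoate (tiglate).

## Route

Step 1
Reactants: 1 2‑bromo‑5‑(hydroxymethyl)phenol; 2 oxetan‑3‑one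
Product: 4 3‑[2‑hydroxy‑4‑(hydroxymethyl)phenyl]oxetan‑3‑ol, via trilithio aryl species 3 (not isolated)
Conditions: n‑BuLi (3.1 equiv), THF, −78 → −20 °C; then 2 (1.2 equiv), −78 → 0 °C; aq NH4Cl
Reagents that add atoms: oxetan‑3‑one (2), O=C1COC1
Why: Two equivalents of n‑BuLi deprotonate the two OH groups and the third performs bromine–lithium exchange, and the ortho‑lithio phenoxide then adds 1,2 to the strained, poorly enolisable ketone of 2 (halogen–metal exchange followed by carbonyl addition); the new carbinol carbon is prochiral, so no stereocenter is formed yet.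

Step 2
Reactants: 4 3‑[2‑hydroxy‑4‑(hydroxymethyl)phenyl]oxetan‑3‑ol; 5 (2E)‑2‑methylbut‑2‑enoyl chloride; 7 2‑methylpropanoic anhydride
Product: 8 2‑(3‑hydroxyoxetan‑3‑yl)‑5‑[(2‑methylpropanoyloxy)methyl]phenyl (2E)‑2‑methylbut‑2‑enoate, via phenol tiglate diol 6 (not isolated)
Conditions: 5 (1.05 equiv), K2CO3 (2.5 equiv), acetone, 0 °C → rt; then 7 (1.2 equiv), DMAP (5 mol%), rt
Reagents that add atoms: (2E)‑2‑methylbut‑2‑enoyl chloride (5), C/C=C(\C)C(Cl)=O; 2‑methylpropanoic anhydride (7), CC(C)C(=O)OC(=O)C(C)C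
Why: K2CO3 ionises only the phenol, so the acyl chloride reacts at the phenoxide oxygen (phenoxide‑selective O‑acylation, no amine base, hence no vinylketene deconjugation of the tiglate), and the anhydride with catalytic DMAP then esterifies the primary benzylic OH much faster than the hindered tertiary oxetanol (nucleophile‑catalysed acylation); no stereocenter is involved and the oxetane tolerates these mildly basic conditions.

Step 3
Reactants: 8 2‑(3‑hydroxyoxetan‑3‑yl)‑5‑[(2‑methylpropanoyloxy)methyl]phenyl (2E)‑2‑methylbut‑2‑enoate; 9 2‑methylpropanoyl bromide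
Product: 11 5‑[(2‑methylpropanoyloxy)methyl]‑2‑{(2R)‑2‑[(2‑methylpropanoyloxy)methyl]oxiran‑2‑yl}phenyl (2E)‑2‑methylbut‑2‑enoate, via (S)‑bromohydrin ester 10 (not isolated)
Conditions: 9 (1.1 equiv), chiral squaramide hydrogen‑bond‑donor catalyst (aryl squaramide of a tert‑leucine 2‑arylpyrrolidine amide, 10 mol%, antipode that delivers bromide to the pro‑S CH2), 4 Å MS, toluene, −40 °C; then Cs2CO3 (2.0 equiv), MeCN, 0 °C → rt
Reagents that add atoms: 2‑methylpropanoyl bromide (9), CC(C)C(Br)=O
Why: Proposed new method: catalytic enantioselective acylative ring‑opening desymmetrisation of a prochiral 3‑aryloxetan‑3‑ol with an acyl bromide — the two N–H donors of the squaramide bind bromide and ionise the oxetane·acyl bromide pair into a contact ion pair of a strained O‑acyloxetanium and catalyst‑bound bromide, the tertiary OH (hydrogen‑bonded to the catalyst) and the aryl group are told apart in the chiral pocket, and the bound bromide opens the oxonium by SN2 at the pro‑S CH2 only, which fixes the carbinol carbon as (S) in 10 without any bond to it being made or broken; Cs2CO3 then closes the oxirane by 3‑exo‑tet Williamson displacement of bromide by the tertiary alkoxide, again leaving the stereocenter untouched, so (S)‑10 becomes (R)‑11 only through the change in CIP priorities; the closest known reaction types are the squaramide‑catalysed enantioselective Me3SiBr opening of 3‑substituted oxetanes and the racemic Lewis‑acid‑promoted cleavage of cyclic ethers by acyl halides.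

## Compound list

1 | 2‑bromo‑5‑(hydroxymethyl)phenol (4‑bromo‑3‑hydroxybenzyl alcohol) | OCc1ccc(Br)c(O)c1 | starting material
2 | oxetan‑3‑one | O=C1COC1 | starting material
3 | lithium 2‑lithio‑5‑[(lithiooxy)methyl]phenolate (trilithio aryl species) | [Li]OCc1ccc([Li])c(O[Li])c1 | intermediate
4 | 3‑[2‑hydroxy‑4‑(hydroxymethyl)phenyl]oxetan‑3‑ol (achiral, prochiral at oxetane C3) | OCc1ccc(C2(O)COC2)c(O)c1 | intermediate
5 | (2E)‑2‑methylbut‑2‑enoyl chloride (tigloyl chloride) | C/C=C(\C)C(Cl)=O | starting material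
6 | 5‑(hydroxymethyl)‑2‑(3‑hydroxyoxetan‑3‑yl)phenyl (2E)‑2‑methylbut‑2‑enoate | C/C=C(\C)C(=O)Oc1cc(CO)ccc1C1(O)COC1 | intermediate
7 | 2‑methylpropanoic anhydride (isobutyric anhydride) | CC(C)C(=O)OC(=O)C(C)C | starting material
8 | 2‑(3‑hydroxyoxetan‑3‑yl)‑5‑[(2‑methylpropanoyloxy)methyl]phenyl (2E)‑2‑methylbut‑2‑enoate | C/C=C(\C)C(=O)Oc1cc(COC(=O)C(C)C)ccc1C1(O)COC1 | intermediate
9 | 2‑methylpropanoyl bromide (isobutyryl bromide) | CC(C)C(Br)=O | starting material
10 | 2‑[(2S)‑1‑bromo‑2‑hydroxy‑3‑(2‑methylpropanoyloxy)propan‑2‑yl]‑5‑[(2‑methylpropanoyloxy)methyl]phenyl (2E)‑2‑methylbut‑2‑enoate | C/C=C(\C)C(=O)Oc1cc(COC(=O)C(C)C)ccc1[C@](O)(COC(=O)C(C)C)CBr | intermediate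
11 | 5‑[(2‑methylpropanoyloxy)methyl]‑2‑{(2R)‑2‑[(2‑methylpropanoyloxy)methyl]oxiran‑2‑yl}phenyl (2E)‑2‑methylbut‑2‑enoate | C/C=C(\C)C(=O)Oc1cc(COC(=O)C(C)C)ccc1[C@]1(COC(=O)C(C)C)CO1 | target

## Step count and risks

Total step count: 3. Longest linear sequence: 3 steps (1 → 4 → 8 → 11).

Steps most likely to fail, in order of risk:

**Step 3 (proposed new desymmetrisation and closure).** Possible failures are a racemic background opening (uncatalysed or by adventitious HBr), N‑acylation of the catalyst, acylation of the tertiary OH, and transfer of the ortho tiglate to the tertiary alkoxide during closure. The fallback uses known chemistry, sets out from 8 and comes back at 11. Compound 8 is opened with chloride under chiral Brønsted acid catalysis, a reaction established for 3‑substituted oxetanes: a SPINOL‑derived chiral phosphoric acid (5 mol%), Me3SiCl and water‑doped molecular sieves as a slow HCl source, toluene, rt. With the acid antipode that attacks the pro‑S CH2 this gives the chlorodiol 2‑[(2S)‑1‑chloro‑2,3‑dihydroxypropan‑2‑yl]‑5‑[(2‑methylpropanoyloxy)methyl]phenyl (2E)‑2‑methylbut‑2‑enoate F1. The primary OH of F1 is esterified selectively with 7 (1.1 equiv, 2,4,6‑collidine, DMAP 5 mol%, CH2Cl2, −20 °C) to give the chlorohydrin ester 2‑[(2S)‑1‑chloro‑2‑hydroxy‑3‑(2‑methylpropanoyloxy)propan‑2‑yl]‑5‑[(2‑methylpropanoyloxy)methyl]phenyl (2E)‑2‑methylbut‑2‑enoate F2. Cs2CO3 in MeCN then closes the oxirane to 11.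

**Step 1 (unprotected trilithio arene).** Possible failures are poor solubility of the trianion, butylation of the aryllithium by the 1‑bromobutane formed, and low conversion with 2. The fallback sets out from 1 and comes back at 4. Compound 1 is silylated on both oxygens (iPr3SiCl, imidazole, DMF) to give [2‑bromo‑5‑({[tri(propan‑2‑yl)silyl]oxy}methyl)phenoxy]tri(propan‑2‑yl)silane F3; the bulky silyl group is chosen because its O→C shift onto an ortho‑lithio carbon is slow at −78 °C. Exchange with one equivalent of n‑BuLi in THF at −78 °C gives 2‑{[tri(propan‑2‑yl)silyl]oxy}‑4‑({[tri(propan‑2‑yl)silyl]oxy}methyl)phenyllithium F4. This is trapped with 2 at −78 °C to give 3‑[2‑{[tri(propan‑2‑yl)silyl]oxy}‑4‑({[tri(propan‑2‑yl)silyl]oxy}methyl)phenyl]oxetan‑3‑ol F5. Bu4NF in THF at 0 °C removes both silyl groups and returns 4.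

**Step 2 (one‑pot chemoselective double acylation).** Possible failures are incomplete phenol selectivity, DMAP‑mediated scrambling of the aryl ester, and opening of the oxetane by the ortho phenoxide. The fallback sets out from 4 and comes back at 8. The order is reversed and the first acylation is enzymatic: immobilised Candida antarctica lipase B with 7 in tert‑butyl methyl ether at rt esterifies only the primary benzylic OH and gives [3‑hydroxy‑4‑(3‑hydroxyoxetan‑3‑yl)phenyl]methyl 2‑methylpropanoate F6. Compound 5 with K2CO3 in acetone at 0 °C then acylates the remaining phenol to give 8.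

## Further compounds

F1 | step 3 | 2‑[(2S)‑1‑chloro‑2,3‑dihydroxypropan‑2‑yl]‑5‑[(2‑methylpropanoyloxy)methyl]phenyl (2E)‑2‑methylbut‑2‑enoate | C/C=C(\C)C(=O)Oc1cc(COC(=O)C(C)C)ccc1[C@](O)(CO)CCl
F2 | step 3 | 2‑[(2S)‑1‑chloro‑2‑hydroxy‑3‑(2‑methylpropanoyloxy)propan‑2‑yl]‑5‑[(2‑methylpropanoyloxy)methyl]phenyl (2E)‑2‑methylbut‑2‑enoate | C/C=C(\C)C(=O)Oc1cc(COC(=O)C(C)C)ccc1[C@](O)(COC(=O)C(C)C)CCl
F3 | step 1 | [2‑bromo‑5‑({[tri(propan‑2‑yl)silyl]oxy}methyl)phenoxy]tri(propan‑2‑yl)silane | CC(C)[Si](OCc1ccc(Br)c(O[Si](C(C)C)(C(C)C)C(C)C)c1)(C(C)C)C(C)C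
F4 | step 1 | 2‑{[tri(propan‑2‑yl)silyl]oxy}‑4‑({[tri(propan‑2‑yl)silyl]oxy}methyl)phenyllithium | CC(C)[Si](OCc1ccc([Li])c(O[Si](C(C)C)(C(C)C)C(C)C)c1)(C(C)C)C(C)C
F5 | step 1 | 3‑[2‑{[tri(propan‑2‑yl)silyl]oxy}‑4‑({[tri(propan‑2‑yl)silyl]oxy}methyl)phenyl]oxetan‑3‑ol | CC(C)[Si](OCc1ccc(C2(O)COC2)c(O[Si](C(C)C)(C(C)C)C(C)C)c1)(C(C)C)C(C)C
F6 | step 2 | [3‑hydroxy‑4‑(3‑hydroxyoxetan‑3‑yl)phenyl]methyl 2‑methylpropanoate | CC(C)C(=O)OCc1ccc(C2(O)COC2)c(O)c1
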